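**Retrosynthetic overview**
- The target is (3S)-7,2',4'-trihydroxy-6,5'-diprenylisoflavanone. The last operations are removal of the silyl ethers on O7 and O4' and, before that, closure of ring C (O1–C2 bond) by 6-endo oxa-Michael addition with catalyst-controlled protonation at C3. Rings A and B come from the starting aldehyde; ring C is the only ring formed.
- The α-aryl enone (C2 as an exocyclic CH2 on C3) comes from Peterson methylenation of one carbonyl of a symmetric 2,2'-dihydroxy-5,5'-diprenylbenzil, whose two carbonyl carbons become C4 and C3.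
- Feature on which the strategy rests: C6 of ring A is para to the oxygen on C8a, C5' of ring B is para to the oxygen on C2', and both rings are the same 2,4-dioxygenated 5-prenylphenyl unit. Both C-prenyl bonds (C6–C1'' and C5'–C1''') are therefore disconnected together to prenyl ethers on those two oxygens, through a twofold Claisen–Cope (para-Claisen) rearrangement.
- The bis(prenyl ether) benzil comes from reductive dimerisation and oxidation of 4-silyloxy-2-prenyloxybenzaldehyde, made from 2,4-dihydroxybenzaldehyde.

Key step: step 5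

Assumption: CIP analysis of the given SMILES gives (3S) at C3; the facial sense of the catalyst in step 8 cannot be predicted with confidence, so the pseudoenantiomer that gives (3S)-17 is chosen by trial.

**Route**

Step 1
Reactants: 1 2,4-dihydroxybenzaldehyde; 2 tert-butyldimethylsilyl chloride
Product: 3 4-(tert-butyldimethylsilyloxy)-2-hydroxybenzaldehyde
Conditions: TBSCl (1.05 equiv), imidazole, CH2Cl2, 0 °C
Reagents that add atoms: tert-butyldimethylsilyl chloride, CC(C)(C)[Si](C)(C)Cl
Why: Selective O-silylation should occur at the 4-hydroxyl, which is the more acidic and unhindered phenol, while the 2-hydroxyl is held in a hydrogen bond to the aldehyde.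

Step 2
Reactants: 3 4-(tert-butyldimethylsilyloxy)-2-hydroxybenzaldehyde; 4 3-methylbut-2-en-1-ol
Product: 5 4-(tert-butyldimethylsilyloxy)-2-(3-methylbut-2-enyloxy)benzaldehyde
Conditions: PPh3, DIAD, THF, 0 °C → rt
Reagents that add atoms: 3-methylbut-2-en-1-ol, CC(C)=CCO
Why: Mitsunobu etherification of the acidic chelated phenol with a primary allylic alcohol runs under neutral conditions, so no free phenoxide or carbonate is present to cleave or transfer the aryl silyl ether.

Step 3
Reactants: 5 4-(tert-butyldimethylsilyloxy)-2-(3-methylbut-2-enyloxy)benzaldehyde (two molecules)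
Product: 6 1,2-bis[4-(tert-butyldimethylsilyloxy)-2-(3-methylbut-2-enyloxy)phenyl]ethane-1,2-diol (dl/meso mixture)
Conditions: SmI2 (1.1 equiv per aldehyde), THF, −78 °C → rt; aq. NH4Cl
Reagents that add atoms: none
Why: Reductive pinacol coupling, in which one-electron reduction gives aryl ketyl radicals that should dimerise faster than they can add to the remote trisubstituted alkene when no HMPA is present; the prenyl and silyl ethers are inert to SmI2 in THF, and the diastereomer mixture is of no consequence because both carbinols are oxidised next.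

Step 4
Reactants: 6 1,2-bis[4-(tert-butyldimethylsilyloxy)-2-(3-methylbut-2-enyloxy)phenyl]ethane-1,2-diol
Product: 8 1,2-bis[4-(tert-butyldimethylsilyloxy)-2-(3-methylbut-2-enyloxy)phenyl]ethane-1,2-dione, via benzoin 7 (not isolated)
Conditions: IBX (3 equiv), DMSO, rt
Reagents that add atoms: none
Why: IBX oxidation of a 1,2-diol should stop at the 1,2-diketone without glycol cleavage and leaves trisubstituted alkenes and aryl silyl ethers alone at room temperature.

Step 5
Reactants: 8 1,2-bis[4-(tert-butyldimethylsilyloxy)-2-(3-methylbut-2-enyloxy)phenyl]ethane-1,2-dione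
Product: 12 1,2-bis[4-(tert-butyldimethylsilyloxy)-2-hydroxy-5-(3-methylbut-2-enyl)phenyl]ethane-1,2-dione, via first dienone 9 (not isolated), via monophenol 10 (not isolated), via second dienone 11 (not isolated)
Conditions: PhNEt2 (degassed, dilute), 190 °C, sealed tube, Ar, dark
Reagents that add atoms: none
Why: Each aryl prenyl ether should undergo an aromatic Claisen [3,3] shift to the ortho carbon between the two oxygens (or to the acyl-bearing ipso carbon), giving a cyclohexa-2,4-dienone with an inverted 1,1-dimethylallyl group such as 9; a second [3,3] (Cope) shift then carries the allyl unit to the carbon para to the original ether oxygen, which restores the normal prenyl connectivity, and tautomerisation gives the phenol. The same sequence on the other ring takes 10 through 11 to 12, so the bonds that become C6–C1'' and C5'–C1''' of the target are both formed in one heating. The closest known reaction type is the para-Claisen (Claisen–Cope) rearrangement of aryl prenyl ethers that stand ortho to an acyl group, used for para C-prenylation of ortho-acyl phenols. The step closes no ring and creates no stereocentre. The selectivity needed is para over ortho delivery on both rings: the ortho dienone holds a tertiary allyl group wedged between a carbonyl and the bulky silyloxy group, which should speed the Cope shift relative to enolisation, the ipso dienone cannot enolise at all, and the aniline solvent buffers adventitious acid that would ionise the prenyl ether. Each phenol set free is para, not ortho, to the new prenyl group and is hydrogen-bonded to its carbonyl, so chroman formation and abnormal-Claisen follow-up are not open to it.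

Step 6
Reactants: 12 1,2-bis[4-(tert-butyldimethylsilyloxy)-2-hydroxy-5-(3-methylbut-2-enyl)phenyl]ethane-1,2-dione; 13 (trimethylsilyl)methylmagnesium chloride
Product: 14 2-hydroxy-1,2-bis[4-(tert-butyldimethylsilyloxy)-2-hydroxy-5-(3-methylbut-2-enyl)phenyl]-3-(trimethylsilyl)propan-1-one (racemic)
Conditions: Me3SiCH2MgCl (3.5 equiv), THF, −78 → 0 °C; aq. NH4Cl
Reagents that add atoms: (trimethylsilyl)methylmagnesium chloride, C[Si](C)(C)C[Mg]Cl
Why: Grignard 1,2-addition (first stage of a Peterson olefination) in which two equivalents deprotonate the phenols and the third adds to one of the two symmetry-equivalent carbonyls; the neighbouring magnesium alkoxide and the crowded new centre should block a second addition, and a magnesium β-silyl alkoxide does not eliminate, so the β-hydroxysilane is isolated.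

Step 7
Reactants: 14 2-hydroxy-1,2-bis[4-(tert-butyldimethylsilyloxy)-2-hydroxy-5-(3-methylbut-2-enyl)phenyl]-3-(trimethylsilyl)propan-1-one
Product: 15 1,2-bis[4-(tert-butyldimethylsilyloxy)-2-hydroxy-5-(3-methylbut-2-enyl)phenyl]prop-2-en-1-one
Conditions: CSA (10 mol%), CH2Cl2, 0 °C; short silica pad, used at once
Reagents that add atoms: none
Why: Acid-promoted Peterson elimination, in which the tertiary carbinol ionises to a cation stabilised by the electron-rich ring and the β-silicon and loses the silyl group to give the 1,1-disubstituted alkene; the non-basic medium should keep the chelated ring-A phenol from adding to the enone, and the stereocentre of 14 is destroyed here.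

Step 8
Reactants: 15 1,2-bis[4-(tert-butyldimethylsilyloxy)-2-hydroxy-5-(3-methylbut-2-enyl)phenyl]prop-2-en-1-one
Product: 17 (3S)-7-(tert-butyldimethylsilyloxy)-3-[4-(tert-butyldimethylsilyloxy)-2-hydroxy-5-(3-methylbut-2-enyl)phenyl]-6-(3-methylbut-2-enyl)chroman-4-one, via chromenol enol 16 (not isolated)
Conditions: N-[3,5-bis(trifluoromethyl)phenyl]-N'-(9-deoxy-epi-quinidin-9-yl or 9-deoxy-epi-quinin-9-yl)thiourea (10 mol%, the pseudoenantiomer that furnishes 3S), PhMe, −40 °C; AcOH quench at −40 °C
Reagents that add atoms: none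
Why: Proposed new method: a tandem intramolecular oxa-Michael addition/enantioselective protonation, not yet shown for 2-hydroxyaryl α-aryl vinyl ketones, in which the quinuclidine nitrogen deprotonates the acidic chelated ring-A phenol while the thiourea binds the ketone, 6-endo-trig attack of the phenoxide on the unsubstituted CH2 terminus closes ring C to the catalyst-bound enol 16, and the quinuclidinium N–H then delivers the proton to one face of C3 inside the hydrogen-bonded ion pair, so that C3 is set by the chiral proton shuttle and not by C–O bond formation; the ring-B phenol could only close by a disfavoured 5-endo-trig path, the closest known reaction types are cinchona- and guanidine-catalysed conjugate addition/enantioselective protonation of α-substituted acrylates with thiols and thiourea-catalysed intramolecular oxa-Michael closure of 2'-hydroxy enones to chromanones, and low temperature, low loading and an acid quench are meant to keep the weakly basic catalyst from epimerising the product.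

Step 9
Reactants: 17 (3S)-7-(tert-butyldimethylsilyloxy)-3-[4-(tert-butyldimethylsilyloxy)-2-hydroxy-5-(3-methylbut-2-enyl)phenyl]-6-(3-methylbut-2-enyl)chroman-4-one
Product: 18 (3S)-3-[2,4-dihydroxy-5-(3-methylbut-2-enyl)phenyl]-7-hydroxy-6-(3-methylbut-2-enyl)chroman-4-one
Conditions: Et3N·3HF (excess), THF, 0 °C → rt
Reagents that add atoms: none
Why: Fluoride cleavage of the two aryl silyl ethers under mildly acidic, non-basic conditions should spare the enolisable C3–H of the α-aryl ketone and should not cyclise the ortho-prenylphenols that are set free.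

**Compound list**
1 | 2,4-dihydroxybenzaldehyde | O=Cc1ccc(O)cc1O | starting material
2 | tert-butyldimethylsilyl chloride | CC(C)(C)[Si](C)(C)Cl | starting material
3 | 4-(tert-butyldimethylsilyloxy)-2-hydroxybenzaldehyde | O=Cc1ccc(O[Si](C)(C)C(C)(C)C)cc1O | intermediate
4 | 3-methylbut-2-en-1-ol | CC(C)=CCO | starting material
5 | 4-(tert-butyldimethylsilyloxy)-2-(3-methylbut-2-enyloxy)benzaldehyde | CC(C)=CCOc1cc(O[Si](C)(C)C(C)(C)C)ccc1C=O | intermediate
6 | 1,2-bis[4-(tert-butyldimethylsilyloxy)-2-(3-methylbut-2-enyloxy)phenyl]ethane-1,2-diol (dl/meso mixture) | CC(C)=CCOc1cc(O[Si](C)(C)C(C)(C)C)ccc1C(O)C(O)c1ccc(O[Si](C)(C)C(C)(C)C)cc1OCC=C(C)C | intermediate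
7 | benzoin: 2-hydroxy-1,2-bis[4-(tert-butyldimethylsilyloxy)-2-(3-methylbut-2-enyloxy)phenyl]ethanone (racemic, not isolated) | CC(C)=CCOc1cc(O[Si](C)(C)C(C)(C)C)ccc1C(O)C(=O)c1ccc(O[Si](C)(C)C(C)(C)C)cc1OCC=C(C)C | intermediate
8 | 1,2-bis[4-(tert-butyldimethylsilyloxy)-2-(3-methylbut-2-enyloxy)phenyl]ethane-1,2-dione (key-step precursor) | CC(C)=CCOc1cc(O[Si](C)(C)C(C)(C)C)ccc1C(=O)C(=O)c1ccc(O[Si](C)(C)C(C)(C)C)cc1OCC=C(C)C | intermediate
9 | first dienone: 8 in which one ring is a 5-silyloxy-6-(2-methylbut-3-en-2-yl)cyclohexa-2,4-dien-1-one bearing the diketone at C2 (racemic, not isolated) | C=CC(C)(C)C1C(=O)C(C(=O)C(=O)c2ccc(O[Si](C)(C)C(C)(C)C)cc2OCC=C(C)C)=CC=C1O[Si](C)(C)C(C)(C)C | intermediate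
10 | monophenol: 1-[4-(tert-butyldimethylsilyloxy)-2-hydroxy-5-(3-methylbut-2-enyl)phenyl]-2-[4-(tert-butyldimethylsilyloxy)-2-(3-methylbut-2-enyloxy)phenyl]ethane-1,2-dione (not isolated) | CC(C)=CCOc1cc(O[Si](C)(C)C(C)(C)C)ccc1C(=O)C(=O)c1cc(CC=C(C)C)c(O[Si](C)(C)C(C)(C)C)cc1O | intermediate
11 | second dienone: 10 in which the prenyl ether ring is a 5-silyloxy-6-(2-methylbut-3-en-2-yl)cyclohexa-2,4-dien-1-one bearing the diketone at C2 (racemic, not isolated) | C=CC(C)(C)C1C(=O)C(C(=O)C(=O)c2cc(CC=C(C)C)c(O[Si](C)(C)C(C)(C)C)cc2O)=CC=C1O[Si](C)(C)C(C)(C)C | intermediate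
12 | 1,2-bis[4-(tert-butyldimethylsilyloxy)-2-hydroxy-5-(3-methylbut-2-enyl)phenyl]ethane-1,2-dione (key-step product) | CC(C)=CCc1cc(C(=O)C(=O)c2cc(CC=C(C)C)c(O[Si](C)(C)C(C)(C)C)cc2O)c(O)cc1O[Si](C)(C)C(C)(C)C | intermediate
13 | (trimethylsilyl)methylmagnesium chloride | C[Si](C)(C)C[Mg]Cl | starting material
14 | 2-hydroxy-1,2-bis[4-(tert-butyldimethylsilyloxy)-2-hydroxy-5-(3-methylbut-2-enyl)phenyl]-3-(trimethylsilyl)propan-1-one (racemic) | CC(C)=CCc1cc(C(=O)C(O)(C[Si](C)(C)C)c2cc(CC=C(C)C)c(O[Si](C)(C)C(C)(C)C)cc2O)c(O)cc1O[Si](C)(C)C(C)(C)C | intermediate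
15 | 1,2-bis[4-(tert-butyldimethylsilyloxy)-2-hydroxy-5-(3-methylbut-2-enyl)phenyl]prop-2-en-1-one | CC(C)=CCc1cc(C(=O)C(=C)c2cc(CC=C(C)C)c(O[Si](C)(C)C(C)(C)C)cc2O)c(O)cc1O[Si](C)(C)C(C)(C)C | intermediate
16 | chromenol enol: 7-(tert-butyldimethylsilyloxy)-3-[4-(tert-butyldimethylsilyloxy)-2-hydroxy-5-(3-methylbut-2-enyl)phenyl]-6-(3-methylbut-2-enyl)-2H-chromen-4-ol (not isolated) | CC(C)=CCc1cc2c(cc1O[Si](C)(C)C(C)(C)C)OCC(c1cc(CC=C(C)C)c(O[Si](C)(C)C(C)(C)C)cc1O)=C2O | intermediate
17 | (3S)-7-(tert-butyldimethylsilyloxy)-3-[4-(tert-butyldimethylsilyloxy)-2-hydroxy-5-(3-methylbut-2-enyl)phenyl]-6-(3-methylbut-2-enyl)chroman-4-one | CC(C)=CCc1cc2c(cc1O[Si](C)(C)C(C)(C)C)OC[C@H](c1cc(CC=C(C)C)c(O[Si](C)(C)C(C)(C)C)cc1O)C2=O | intermediate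
18 | (3S)-3-[2,4-dihydroxy-5-(3-methylbut-2-enyl)phenyl]-7-hydroxy-6-(3-methylbut-2-enyl)chroman-4-one | CC(C)=CCc1cc2c(cc1O)OC[C@H](c1cc(CC=C(C)C)c(O)cc1O)C2=O | target

**Step count**
Total steps: 9. Longest linear sequence: 9 steps, from 2,4-dihydroxybenzaldehyde.

**Steps most likely to fail**

1. Step 8 (proposed new method). The proton transfer to the enol may show too little facial discrimination, uncatalysed closure may compete, or the amine catalyst may erode the C3 configuration of the product through enolisation. The fallback uses known chemistry only, sets out from 15 and comes back to the route at the target 18. A catalytic amount of Et3N in CH2Cl2 should close ring C without stereocontrol to the racemic 7,4'-bis(silyl) isoflavanone F1, the usual behaviour of 2'-hydroxy α-methylene deoxybenzoins. TBSCl and imidazole then cap the 2'-phenol to give the racemic tris(silyl) isoflavanone F2. Asymmetric transfer hydrogenation under dynamic kinetic resolution with RuCl[(S,S)-TsDPEN](p-cymene) (divalent ruthenium) and HCO2H/Et3N, a reaction type established for isoflavanones, should give the cis-(3S,4S)-isoflavan-4-ol F3. Here C3 equilibrates through the enol while one enantiomer is reduced faster; the (S,S) catalyst is expected, by analogy with aryl ketones, to give the (4S) carbinol, and the cis relationship then fixes (3S). Dess–Martin periodinane in CH2Cl2 at 0 °C should return the ketone without touching C3, giving the (3S)-tris(silyl) isoflavanone F4. The conditions of step 9 then remove all three silyl groups to give 18.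

2. Step 5 (key step). On one or both rings the Cope shift may fail to outrun enolisation of the ortho dienone, leaving a 1,1-dimethylallyl group on the carbon between the two oxygens. The prenyl ether may also ionise and scramble, or the diketone may be trapped by an intramolecular carbonyl-ene reaction with the prenyl alkene at the temperature needed. The fallback installs the prenyl groups by cross-coupling, sets out from 3 and comes back at 12. NBS in MeCN at 0 °C should brominate para to the free hydroxyl to give 5-bromo-4-(tert-butyldimethylsilyloxy)-2-hydroxybenzaldehyde F5. MOMCl and i-Pr2NEt give the 2-methoxymethyl ether F6. Stille coupling with tributyl(3-methylbut-2-enyl)stannane and Pd(PPh3)4 (zerovalent palladium) in DMF at 90 °C should give 4-(tert-butyldimethylsilyloxy)-2-(methoxymethoxy)-5-(3-methylbut-2-enyl)benzaldehyde F7. SmI2 coupling as in step 3 gives the diol F8, and IBX as in step 4 gives the bis(methoxymethyl) benzil F9. ZnBr2 and n-PrSH in CH2Cl2 at 0 °C then remove the two methoxymethyl groups ortho to the carbonyls to give 12.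

3. Step 6. The two phenoxides formed first may deactivate both carbonyls, or draw the diketone into cyclic hemiketal forms, so that addition stalls. The more forcing conditions then needed may bring silyl transfer or a second addition. The fallback masks the phenols briefly so that a single equivalent of nucleophile meets a neutral diketone; it sets out from 12 and comes back at 14. Me3SiCl and Et3N in CH2Cl2 at 0 °C give the 2,2'-bis(trimethylsilyl ether) of the benzil F10, used crude. Me3SiCH2MgCl (1.2 equiv) in THF at −78 °C should give the mono-adduct bis(trimethylsilyl ether) F11. Aqueous citric acid in THF then hydrolyses the two labile aryl trimethylsilyl ethers, leaving the tert-butyldimethylsilyl ethers, to give 14.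

**Further compounds**
F1 | step 8 | racemic 7-(tert-butyldimethylsilyloxy)-3-[4-(tert-butyldimethylsilyloxy)-2-hydroxy-5-(3-methylbut-2-enyl)phenyl]-6-(3-methylbut-2-enyl)chroman-4-one | CC(C)=CCc1cc2c(cc1O[Si](C)(C)C(C)(C)C)OCC(c1cc(CC=C(C)C)c(O[Si](C)(C)C(C)(C)C)cc1O)C2=O
F2 | step 8 | racemic 7-(tert-butyldimethylsilyloxy)-3-[2,4-bis(tert-butyldimethylsilyloxy)-5-(3-methylbut-2-enyl)phenyl]-6-(3-methylbut-2-enyl)chroman-4-one | CC(C)=CCc1cc2c(cc1O[Si](C)(C)C(C)(C)C)OCC(c1cc(CC=C(C)C)c(O[Si](C)(C)C(C)(C)C)cc1O[Si](C)(C)C(C)(C)C)C2=O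
F3 | step 8 | (3S,4S)-7-(tert-butyldimethylsilyloxy)-3-[2,4-bis(tert-butyldimethylsilyloxy)-5-(3-methylbut-2-enyl)phenyl]-6-(3-methylbut-2-enyl)chroman-4-ol (cis) | CC(C)=CCc1cc2c(cc1O[Si](C)(C)C(C)(C)C)OC[C@H](c1cc(CC=C(C)C)c(O[Si](C)(C)C(C)(C)C)cc1O[Si](C)(C)C(C)(C)C)[C@@H]2O
F4 | step 8 | (3S)-7-(tert-butyldimethylsilyloxy)-3-[2,4-bis(tert-butyldimethylsilyloxy)-5-(3-methylbut-2-enyl)phenyl]-6-(3-methylbut-2-enyl)chroman-4-one | CC(C)=CCc1cc2c(cc1O[Si](C)(C)C(C)(C)C)OC[C@H](c1cc(CC=C(C)C)c(O[Si](C)(C)C(C)(C)C)cc1O[Si](C)(C)C(C)(C)C)C2=O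
F5 | step 5 | 5-bromo-4-(tert-butyldimethylsilyloxy)-2-hydroxybenzaldehyde | O=Cc1cc(Br)c(O[Si](C)(C)C(C)(C)C)cc1O
F6 | step 5 | 5-bromo-4-(tert-butyldimethylsilyloxy)-2-(methoxymethoxy)benzaldehyde | COCOc1cc(O[Si](C)(C)C(C)(C)C)c(Br)cc1C=O
F7 | step 5 | 4-(tert-butyldimethylsilyloxy)-2-(methoxymethoxy)-5-(3-methylbut-2-enyl)benzaldehyde | COCOc1cc(O[Si](C)(C)C(C)(C)C)c(CC=C(C)C)cc1C=O
F8 | step 5 | 1,2-bis[4-(tert-butyldimethylsilyloxy)-2-(methoxymethoxy)-5-(3-methylbut-2-enyl)phenyl]ethane-1,2-diol (dl/meso mixture) | COCOc1cc(O[Si](C)(C)C(C)(C)C)c(CC=C(C)C)cc1C(O)C(O)c1cc(CC=C(C)C)c(O[Si](C)(C)C(C)(C)C)cc1OCOC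
F9 | step 5 | 1,2-bis[4-(tert-butyldimethylsilyloxy)-2-(methoxymethoxy)-5-(3-methylbut-2-enyl)phenyl]ethane-1,2-dione | COCOc1cc(O[Si](C)(C)C(C)(C)C)c(CC=C(C)C)cc1C(=O)C(=O)c1cc(CC=C(C)C)c(O[Si](C)(C)C(C)(C)C)cc1OCOC
F10 | step 6 | 1,2-bis[4-(tert-butyldimethylsilyloxy)-5-(3-methylbut-2-enyl)-2-(trimethylsilyloxy)phenyl]ethane-1,2-dione | CC(C)=CCc1cc(C(=O)C(=O)c2cc(CC=C(C)C)c(O[Si](C)(C)C(C)(C)C)cc2O[Si](C)(C)C)c(O[Si](C)(C)C)cc1O[Si](C)(C)C(C)(C)C
F11 | step 6 | 2-hydroxy-1,2-bis[4-(tert-butyldimethylsilyloxy)-5-(3-methylbut-2-enyl)-2-(trimethylsilyloxy)phenyl]-3-(trimethylsilyl)propan-1-one (racemic) | CC(C)=CCc1cc(C(=O)C(O)(C[Si](C)(C)C)c2cc(CC=C(C)C)c(O[Si](C)(C)C(C)(C)C)cc2O[Si](C)(C)C)c(O[Si](C)(C)C)cc1O[Si](C)(C)C(C)(C)C
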